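**Analysis of the target**

The target is a daucane sesquiterpenoid ester: a trans-fused hydroazulene in which cyclopentane ring A (C1–C5) shares the C1–C5 bond with seven-membered ring B (C5–C10 plus C1). Numbering used throughout: C1 is the quaternary carbon with the angular methyl group, C4 the isopropyl carbinol, C5 the ring-fusion CH, C6 the carbon bearing the 3,4-dimethoxybenzoate, C7 a methylene, C8 (methyl-bearing) and C9 the epoxide carbons, C10 a methylene. The six stereocentres are (1R,4R,5S,6S,8R,9S). With β defined as the face of the angular methyl group, the C4 hydroxyl is β, H-5 is α (trans fusion), and the C6 acyloxy group and the epoxide oxygen are both α. The C4 and C6 oxygens are therefore 1,3-anti across C5, and the epoxide is syn to the C6 oxygen. Sensitive groups are the trisubstituted epoxide (it faces a tertiary alcohol that can open it under acid), the tertiary carbinol (dehydration), and the C4–C5–C6 dioxygenated unit, which at any ketone stage can suffer retro-aldol cleavage, β-elimination or epimerisation at C5. The difficulty lies in the seven-membered ring, the quaternary C1 beside the ring fusion, and the C4–C5–C6 triad wedged between two fully substituted carbons. The strategy rests on ring B: its C6 oxygen and its methylated C8=C9 unsaturation are separated by the single methylene C7, which is the pattern formed when a 1-siloxyvinyl group on a cyclopropane made of C5, C1 and C10 takes up a two-carbon alkyne unit between C7 and C10.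

**Retrosynthetic reasoning**

Compound numbers are those of the steps below.

- **Ester (21 ⇒ 19 + 20).** The C6–O acyl bond is cut last. The aryl ester is the group least tolerant of hydride and organometallic reagents, and the free C6 hydroxyl is needed one step earlier to direct the epoxidation. The forward step must acylate a secondary alcohol beside a tertiary alcohol and an epoxide under non-acidic conditions.

- **Epoxide (19 ⇒ 18).** The two C–O bonds at C8 and C9 are cut next, because the epoxide is the most fragile function and should be carried through as few steps as possible. In 18 the homoallylic 6α-hydroxyl lies on the face that must receive the oxygen, so a metal-bound peroxide delivered from that hydroxyl should give the α-epoxide.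

- **C6 configuration (18 ⇒ 17 ⇒ 16).** The C6–H bond is cut to give β-hydroxy ketone 17. The tertiary C4 hydroxyl sits on the β face and can carry a borohydride to the β face of the C6 carbonyl, giving the 1,3-anti diol. Ketone 17 is traced to diol 16, its C6 epimer, by oxidation. This detour is deliberate: C6 has to be held at the alcohol level while C4 is built, and the configuration that simple hydride reduction is expected to give (6β) is the wrong one, so it is erased and reset by the directed reduction.

- **Isopropyl group (16 ⇒ 15).** The C4–isopropyl bond is cut to the C4 ketone 15. The addition is placed after C5 has become a trans-fused methine, so that the incoming nucleophile is steered to the α face by H-5, by the angular methyl group and by the 6β-oxygen, all of which leave that face open.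

- **Masks (15 ⇒ 14 ⇒ 13 ⇒ 11).** The C4 ketal, the silicon on C9 and the enol silyl ether at C6 are removed in reverse order. The cycloadduct 11 is a vinylogous orthoester, so its enol ether must be opened by a fluoride source and not by acid. The resulting ketone 12 is β,γ-unsaturated with an epimerisable C5, so it is reduced at once. The acid steps are held back until only an alcohol, a ketal and a vinylsilane remain.

- **Key disconnection (11 ⇒ 9 + 10).** Bonds C7–C8 and C9–C10 are cut and C5–C10 is reconnected, turning ring B of 11 into the siloxyvinyl cyclopropane 9 and the two-carbon alkyne 10. This is chosen over cuts in ring A because it gives ring B with exactly the needed functionality (one masked ketone at C6, one alkene at C8=C9) and no redox correction. The forward reaction must open the methylene bond C5–C10 and not the fusion bond C5–C1, and must put the methyl group on C8. The accepted steric model for this cycloaddition places the larger alkyne substituent away from the first-formed bond, so a methyl group as the only substituent would be expected on C9. Alkyne 10 therefore carries a removable silyl group, which takes the C9 position and leaves the methyl group on C8.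

- **Precursor (9 ⇒ 8 ⇒ 7 ⇒ 6 ⇒ 5).** These are functional-group changes only: enol silylation of a methyl ketone with one enolisable side, methyl ketone from a carboxylic acid, acid from a methyl ester, ketal from the ring ketone. The ester in 5 is what distinguishes the C6 carbon from the C4 ketone.

- **Cyclopropane (5 ⇒ 4).** Bonds C5–C1 and C5–C10 are cut, giving an intramolecular carbenoid addition to a 1,1-disubstituted alkene. This is the only reagent-controlled stereocentre-forming step and it sets C1 for the whole route. The C5–C10 bond made here is the one opened in the key step.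

- **Chain (4 ⇒ 3 ⇒ 1 + 2).** Diazo transfer and a C–C alkylation of the dianion of 1 with 2 lead back to two commodity chemicals.

**Alternatives that were turned down**

Alternative 1: The disconnection cuts C1–C5 and C1–C10, with a benzene ring supplying C5–C10 of ring B. In the forward step the aryl-tethered α-methyl diazoketone (5R)-2-diazo-5-(2-methoxy-4-methylphenyl)-6-methyl-5-(triethylsilyloxy)heptan-3-one A1 is decomposed by Rh2(O2CCPh3)4 (divalent rhodium). The carbenoid at C1 adds across the ipso–ortho bond of the arene, the three-membered ring so formed opens electrocyclically, and the bicyclic cycloheptatriene A2 results (intramolecular Buchner reaction).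
- For: all of ring B comes from a cheap arene with the C6 oxygen and the C8 methyl in place; quaternary C1 is made in the ring-forming step; the C4 carbinol with its isopropyl group exists in A1 before cyclisation. On that last point it is stronger than the chosen route, which must add a branched nucleophile late.
- Against: A2 is at the triene level, so two of three ring-B alkenes must be removed and the survivor placed at C8=C9, with no obvious selective way. An extra C2 ketone must be deleted. An α-alkyl carbenoid is prone to 1,2-hydride shift. The tertiary benzylic carbinol of A1 must be made enantioenriched and must control C1 across the forming ring. The carbenoid from A1 has two ortho bonds to choose from.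
- Comparison: the chosen cycloaddition delivers ring B at the correct oxidation level, which outweighs the late isopropyl addition; A2 would need several redox corrections that the chosen adduct does not.

Alternative 2: The disconnection cuts C5–C6 and C9–C10. The vinyl diazo ester methyl 2-diazo-3-methylbut-3-enoate A3 and the diene 3-methylfuran A4 are combined under Rh2(PTAD)4 (divalent rhodium; whichever enantiomer gives A5 as drawn). Cyclopropanation of the unsubstituted double bond of A4, followed by a Cope rearrangement of the divinylcyclopropane, gives the oxygen-bridged cycloheptadiene A5.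
- For: this key step is the best precedented and most reliably enantioselective of all four, and A3 and A4 together give all seven ring-B carbons with oxygen at C6 and C9 and the C8 methyl. On reliability of the key step it is stronger than the chosen route.
- Against: C1 is still trigonal in A5, so the quaternary stereocentre must be made later by addition to a hindered tetrasubstituted enoate. All of ring A and the isopropyl group remain to be attached. The ether bridge of A5 ties C6 to C9, so the C9–O bond must be broken and the C8=C9 alkene regenerated before epoxidation. A3 is prone to cyclise with loss of the diazo function before it meets the catalyst, and A4 offers a second, methyl-bearing double bond whose attack would misplace the methyl group.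
- Comparison: the chosen route has ring A and C1 in place before ring B is formed and needs far fewer C–C bonds after the key step than a route through A5.

Alternative 3: The disconnection cuts C4–C5. The monocyclic diketone (6S)-3,6-dimethyl-6-(4-methyl-3-oxopentyl)cyclohept-2-en-1-one A6 is deprotonated at C5 with LiN(SiMe3)2 or an equilibrating base, and the enolate of A6 adds to the pendant isopropyl ketone to give the bicyclic β-hydroxy enone A7.
- For: C4 and C5 are set together, probably under thermodynamic control that favours the isopropyl group trans to C6. No isopropyl organometallic is needed, and the C1 stereocentre of A6 can come from an asymmetric conjugate addition. On control of C4 and C5 it is stronger than the chosen route, which relies on a kinetic protonation and a separate addition.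
- Against: the enolate carbon of A6 is neopentyl and the ketone α-branched, so the aldol equilibrium may favour the open form. γ-Deprotonation of the enone competes. The alkene of A7 is conjugated at C7=C8 and must be moved to C8=C9 before epoxidation.
- Comparison: A7 is the conjugated isomer of 17. The chosen route reaches the same stage with the alkene already at C8=C9 and offers the cycloaddition as a direct ring-B construction.

Key step: step 8

Remark on numbering: daucane numbering as defined above is used for all bicyclic compounds; β is the face of the angular C1 methyl group, α the opposite face.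

Assumption: the (S,S)-bis(oxazoline) ligand of step 3 is taken to give the (1R,5R) product; if the sense of induction is the opposite, its enantiomer is used.

Assumption: 1-(trimethylsilyl)propyne (10), the C-silylated form of propyne, is bought.

**Route**

Step 1
Reactants: 1 methyl acetoacetate; 2 3-chloro-2-methylprop-1-ene
Product: 3 methyl 6-methyl-3-oxohept-6-enoate
Conditions: NaH, THF, 0 °C; n-BuLi, 0 °C; 2, 0 °C → rt; cold 1 M HCl
Reagents that add atoms: none
Why: Acetoacetate dianion alkylation: the more basic terminal carbanion is alkylated by the allylic chloride and the β-keto ester is regenerated on quench.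

Step 2
Reactants: 3 methyl 6-methyl-3-oxohept-6-enoate
Product: 4 methyl 2-diazo-6-methyl-3-oxohept-6-enoate
Conditions: 4-acetamidobenzenesulfonyl azide, Et3N, MeCN, 0 °C → rt
Reagents that add atoms: 4-acetamidobenzenesulfonyl azide, CC(=O)Nc1ccc(cc1)S(=O)(=O)N=[N+]=[N-]
Why: Regitz diazo transfer to an active methylene compound.

Step 3
Reactants: 4 methyl 2-diazo-6-methyl-3-oxohept-6-enoate
Product: 5 methyl (1R,5R)-5-methyl-2-oxobicyclo[3.1.0]hexane-1-carboxylate
Conditions: (CuOTf)2·C6H6 (2.5 mol%), (S,S)-t-Bu-box [2,2'-(propane-2,2-diyl)bis((4S)-4-tert-butyl-4,5-dihydrooxazole)] (6 mol%), toluene, 50 °C, slow addition of 4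
Reagents that add atoms: none
Why: Intramolecular asymmetric cyclopropanation by a monovalent copper carbenoid; the tether enforces cis fusion, so the ligand sets both cyclopropane stereocentres together, including the future C1.

Step 4
Reactants: 5 methyl (1R,5R)-5-methyl-2-oxobicyclo[3.1.0]hexane-1-carboxylate
Product: 6 methyl (1R,5R)-5-methylspiro[bicyclo[3.1.0]hexane-2,2'-[1,3]dioxolane]-1-carboxylate
Conditions: 1,2-bis(trimethylsilyloxy)ethane, TMSOTf (5 mol%), CH2Cl2, −78 → −20 °C; pyridine quench
Reagents that add atoms: 1,2-bis(trimethylsilyloxy)ethane, C[Si](C)(C)OCCO[Si](C)(C)C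
Why: Noyori ketalisation under aprotic low-temperature conditions, chosen because hot protic acid could open the doubly activated cyclopropane by homoconjugate addition.

Step 5
Reactants: 6 methyl (1R,5R)-5-methylspiro[bicyclo[3.1.0]hexane-2,2'-[1,3]dioxolane]-1-carboxylate
Product: 7 (1R,5R)-5-methylspiro[bicyclo[3.1.0]hexane-2,2'-[1,3]dioxolane]-1-carboxylic acid
Conditions: LiOH·H2O, THF–MeOH–H2O, 60 °C; cold 1 M HCl to pH 4
Reagents that add atoms: lithium hydroxide, [Li+].[OH-]
Why: Saponification of a hindered methyl ester; the ketal is stable to base and the cyclopropane is no longer doubly activated.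

Step 6
Reactants: 7 (1R,5R)-5-methylspiro[bicyclo[3.1.0]hexane-2,2'-[1,3]dioxolane]-1-carboxylic acid
Product: 8 1-[(1S,5R)-5-methylspiro[bicyclo[3.1.0]hexane-2,2'-[1,3]dioxolan]-1-yl]ethanone
Conditions: MeLi (2.5 equiv), Et2O, 0 °C → rt; inverse quench into ice-cold water
Reagents that add atoms: methyllithium, [Li]C
Why: Ketone synthesis from a lithium carboxylate and an organolithium: the dilithio gem-diolate is stable until work-up, so no tertiary alcohol forms.

Step 7
Reactants: 8 1-[(1S,5R)-5-methylspiro[bicyclo[3.1.0]hexane-2,2'-[1,3]dioxolan]-1-yl]ethanone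
Product: 9 (1S,5R)-1-[1-(tert-butyldimethylsilyloxy)ethenyl]-5-methylspiro[bicyclo[3.1.0]hexane-2,2'-[1,3]dioxolane]
Conditions: TBSOTf, Et3N, CH2Cl2, 0 °C
Reagents that add atoms: tert-butyldimethylsilyl triflate, CC(C)(C)[Si](C)(C)OS(=O)(=O)C(F)(F)F
Why: Soft enolisation and O-silylation; only the methyl group carries α-hydrogens, so one enol ether forms, and excess amine protects the ketal.

Step 8
Reactants: 9 (1S,5R)-1-[1-(tert-butyldimethylsilyloxy)ethenyl]-5-methylspiro[bicyclo[3.1.0]hexane-2,2'-[1,3]dioxolane]; 10 1-(trimethylsilyl)propyne
Product: 11 (1R)-6-(tert-butyldimethylsilyloxy)-4,4-ethylenedioxy-1,8-dimethyl-9-(trimethylsilyl)bicyclo[5.3.0]deca-5,8-diene (daucane numbering)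
Conditions: [Rh(CO)2Cl]2 (5 mol%), 10 (3 equiv), 1,2-dichloroethane, 80 °C, sealed tube, argon
Reagents that add atoms: none
Why: Monovalent rhodium coordinates the siloxy-substituted vinyl group and inserts into the adjacent unhindered C5–C10 cyclopropane bond to give a σ-alkyl/π-allyl rhodacycle (Rh–C10; allyl C5–C6–C7). Alkyne 10 then inserts at the allyl terminus (C7–C8) and C(sp3)–C(sp2) reductive elimination forms C9–C10, the mechanism accepted for the rhodium-catalysed intermolecular (5+2) cycloaddition of oxygen-substituted vinylcyclopropanes with alkynes, which is the closest known reaction. Ring B closes as a (5+2) cycloaddition, formally a two-carbon insertion into the three-membered ring, with the last bond made by reductive elimination from an eight-membered metallacycle. No stereocentre is created: C1 is a spectator that keeps the configuration from step 3, and C5 becomes trigonal. Bond selectivity: opening the fusion bond C5–C1 would require rhodium to enter at the quaternary carbon and would lead to a bridged ring with a bridgehead enol ether, so the methylene bond C5–C10 should open. Regioselectivity: in the insertion the larger, metal-stabilising Me3Si group avoids the carbon that bonds to C7, so silicon ends on C9 and the methyl group on C8, whereas an alkyne with methyl as its only substituent would be expected to place that methyl group on C9. The rhodium-bound methylene C10 has no β-hydrogen because C1 is quaternary, which closes the usual diene-forming escape. The product is a vinylogous orthoester and is kept away from acid.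

Step 9
Reactants: 11 (1R)-6-(tert-butyldimethylsilyloxy)-4,4-ethylenedioxy-1,8-dimethyl-9-(trimethylsilyl)bicyclo[5.3.0]deca-5,8-diene
Product: 13 (1R,5S,6R)-4,4-ethylenedioxy-1,8-dimethyl-9-(trimethylsilyl)bicyclo[5.3.0]dec-8-en-6-ol (6β-alcohol; daucane numbering), via β-keto ketal 12 (not isolated)
Conditions: TBAF, AcOH, THF, −20 → 0 °C; then MeOH, NaBH4, −20 → 0 °C
Reagents that add atoms: none
Why: Fluoride cleaves the enol silyl ether and acetic acid protonates the enolate at once at C5, expected from the α face away from the nearly perpendicular angular methyl group, giving the trans fusion and leaving no time for ketal β-elimination or alkene migration. The β,γ-unsaturated ketone 12 is reduced in the same flask; hydride should also come from the α face, giving the 6β-alcohol. The C6 configuration is erased in step 13, so either epimer converges.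

Step 10
Reactants: 13 (1R,5S,6R)-4,4-ethylenedioxy-1,8-dimethyl-9-(trimethylsilyl)bicyclo[5.3.0]dec-8-en-6-ol
Product: 14 (1R,5S,6R)-4,4-ethylenedioxy-1,8-dimethylbicyclo[5.3.0]dec-8-en-6-ol
Conditions: TFA (5 equiv), CH2Cl2, 0 °C; aq. NaHCO3; then K2CO3, MeOH, rt
Reagents that add atoms: none
Why: Ipso protodesilylation of a vinylsilane: protonation at C9 gives a tertiary β-silyl cation at C8 that loses silicon, so the alkene stays at C8=C9. The methanolic carbonate wash cleaves any trifluoroacetate formed at C6.

Step 11
Reactants: 14 (1R,5S,6R)-4,4-ethylenedioxy-1,8-dimethylbicyclo[5.3.0]dec-8-en-6-ol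
Product: 15 (1R,5S,6R)-6-hydroxy-1,8-dimethylbicyclo[5.3.0]dec-8-en-4-one
Conditions: 1 M HCl, THF, 0 °C → rt
Reagents that add atoms: water, O
Why: Acid hydrolysis of the dioxolane; dilute acid at room temperature and a short reaction time are chosen to avoid dehydration of the β-hydroxy ketone and enolisation at C5.

Step 12
Reactants: 15 (1R,5S,6R)-6-hydroxy-1,8-dimethylbicyclo[5.3.0]dec-8-en-4-one
Product: 16 (1R,4R,5S,6R)-1,8-dimethyl-4-(propan-2-yl)bicyclo[5.3.0]dec-8-ene-4,6-diol (4β,6β-diol)
Conditions: CeCl3 (4 equiv, dried), iPrMgCl (4 equiv), THF, −78 °C; then 15, −78 → −20 °C; aq. NH4Cl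
Reagents that add atoms: isopropylmagnesium chloride, CC(C)[Mg]Cl
Why: Organocerium addition to an enolisable ketone; the first equivalent deprotonates the C6 hydroxyl and the low basicity suppresses enolisation and retro-aldol. The isopropyl group should enter from the α face, beside H-5 and away from the C5–C6 bond, the angular methyl group and the 6β-alkoxide, giving the 4β-hydroxyl.

Step 13
Reactants: 16 (1R,4R,5S,6R)-1,8-dimethyl-4-(propan-2-yl)bicyclo[5.3.0]dec-8-ene-4,6-diol
Product: 17 (1R,4R,5R)-4-hydroxy-1,8-dimethyl-4-(propan-2-yl)bicyclo[5.3.0]dec-8-en-6-one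
Conditions: Dess–Martin periodinane, NaHCO3, CH2Cl2, 0 °C → rt
Reagents that add atoms: none
Why: Dess–Martin oxidation of the secondary alcohol while the tertiary one is inert; buffered neutral conditions avoid alkene migration into conjugation and retro-aldol.

Step 14
Reactants: 17 (1R,4R,5R)-4-hydroxy-1,8-dimethyl-4-(propan-2-yl)bicyclo[5.3.0]dec-8-en-6-one
Product: 18 (1R,4R,5S,6S)-1,8-dimethyl-4-(propan-2-yl)bicyclo[5.3.0]dec-8-ene-4,6-diol (4β,6α-diol)
Conditions: Me4NBH(OAc)3 (5 equiv), MeCN–AcOH (1:1), −30 → −20 °C; aq. NaHCO3
Reagents that add atoms: none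
Why: Evans–Saksena reduction: the reagent exchanges onto the β-oriented C4 hydroxyl and delivers hydride intramolecularly to the β face of the C6 carbonyl, giving the 1,3-anti diol with the 6α-hydroxyl.

Step 15
Reactants: 18 (1R,4R,5S,6S)-1,8-dimethyl-4-(propan-2-yl)bicyclo[5.3.0]dec-8-ene-4,6-diol
Product: 19 (1R,4R,5S,6S,8R,9S)-8,9-epoxy-1,8-dimethyl-4-(propan-2-yl)bicyclo[5.3.0]decane-4,6-diol (8α,9α-epoxide)
Conditions: VO(acac)2 (5 mol%), t-BuOOH (in decane), CH2Cl2, 0 °C → rt; aq. Na2S2O3
Reagents that add atoms: tert-butyl hydroperoxide, CC(C)(C)OO
Why: Hydroxyl-directed epoxidation: the homoallylic 6α-hydroxyl binds vanadium and delivers the peroxide oxygen to the same face of the trisubstituted alkene, setting C8 and C9; the C4 hydroxyl is too remote to compete.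

Step 16
Reactants: 19 (1R,4R,5S,6S,8R,9S)-8,9-epoxy-1,8-dimethyl-4-(propan-2-yl)bicyclo[5.3.0]decane-4,6-diol; 20 3,4-dimethoxybenzoic acid
Product: 21 CNP0251065.1, the 6-(3,4-dimethoxybenzoate) of 19
Conditions: 20, EDC·HCl, DMAP, CH2Cl2, rt
Reagents that add atoms: none
Why: Steglich esterification: only the secondary C6 hydroxyl is acylated, the tertiary C4 hydroxyl is unreactive and the non-acidic conditions preserve the epoxide.

**Compound list**

1 | methyl acetoacetate | CC(=O)CC(=O)OC | starting material
2 | 3-chloro-2-methylprop-1-ene | CC(=C)CCl | starting material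
3 | methyl 6-methyl-3-oxohept-6-enoate | COC(=O)CC(=O)CCC(C)=C | intermediate
4 | methyl 2-diazo-6-methyl-3-oxohept-6-enoate | COC(=O)C(=[N+]=[N-])C(=O)CCC(C)=C | intermediate
5 | methyl (1R,5R)-5-methyl-2-oxobicyclo[3.1.0]hexane-1-carboxylate | COC(=O)[C@]12C[C@@]1(C)CCC2=O | intermediate
6 | methyl (1R,5R)-5-methylspiro[bicyclo[3.1.0]hexane-2,2'-[1,3]dioxolane]-1-carboxylate | COC(=O)[C@]12C[C@@]1(C)CCC23OCCO3 | intermediate
7 | (1R,5R)-5-methylspiro[bicyclo[3.1.0]hexane-2,2'-[1,3]dioxolane]-1-carboxylic acid | OC(=O)[C@]12C[C@@]1(C)CCC23OCCO3 | intermediate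
8 | 1-[(1S,5R)-5-methylspiro[bicyclo[3.1.0]hexane-2,2'-[1,3]dioxolan]-1-yl]ethanone | CC(=O)[C@]12C[C@@]1(C)CCC23OCCO3 | intermediate
9 | (1S,5R)-1-[1-(tert-butyldimethylsilyloxy)ethenyl]-5-methylspiro[bicyclo[3.1.0]hexane-2,2'-[1,3]dioxolane] | C=C(O[Si](C)(C)C(C)(C)C)[C@]12C[C@@]1(C)CCC23OCCO3 | intermediate
10 | 1-(trimethylsilyl)propyne | CC#C[Si](C)(C)C | starting material
11 | (1R)-6-(tert-butyldimethylsilyloxy)-4,4-ethylenedioxy-1,8-dimethyl-9-(trimethylsilyl)bicyclo[5.3.0]deca-5,8-diene | CC(C)(C)[Si](C)(C)OC1=C2C3(OCCO3)CC[C@]2(C)CC([Si](C)(C)C)=C(C)C1 | intermediate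
12 | (1R,5S)-4,4-ethylenedioxy-1,8-dimethyl-9-(trimethylsilyl)bicyclo[5.3.0]dec-8-en-6-one | O=C2CC(C)=C([Si](C)(C)C)C[C@@]3(C)CCC4(OCCO4)[C@H]23 | intermediate (not isolated)
13 | (1R,5S,6R)-4,4-ethylenedioxy-1,8-dimethyl-9-(trimethylsilyl)bicyclo[5.3.0]dec-8-en-6-ol | O[C@@H]2CC(C)=C([Si](C)(C)C)C[C@@]3(C)CCC4(OCCO4)[C@H]23 | intermediate
14 | (1R,5S,6R)-4,4-ethylenedioxy-1,8-dimethylbicyclo[5.3.0]dec-8-en-6-ol | O[C@@H]2CC(C)=CC[C@@]3(C)CCC4(OCCO4)[C@H]23 | intermediate
15 | (1R,5S,6R)-6-hydroxy-1,8-dimethylbicyclo[5.3.0]dec-8-en-4-one | O[C@@H]2CC(C)=CC[C@@]3(C)CCC(=O)[C@H]23 | intermediate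
16 | (1R,4R,5S,6R)-1,8-dimethyl-4-(propan-2-yl)bicyclo[5.3.0]dec-8-ene-4,6-diol | O[C@@H]2CC(C)=CC[C@@]3(C)CC[C@@](O)(C(C)C)[C@H]23 | intermediate
17 | (1R,4R,5R)-4-hydroxy-1,8-dimethyl-4-(propan-2-yl)bicyclo[5.3.0]dec-8-en-6-one | O=C2CC(C)=CC[C@@]3(C)CC[C@@](O)(C(C)C)[C@H]23 | intermediate
18 | (1R,4R,5S,6S)-1,8-dimethyl-4-(propan-2-yl)bicyclo[5.3.0]dec-8-ene-4,6-diol | O[C@H]2CC(C)=CC[C@@]3(C)CC[C@@](O)(C(C)C)[C@H]23 | intermediate
19 | (1R,4R,5S,6S,8R,9S)-8,9-epoxy-1,8-dimethyl-4-(propan-2-yl)bicyclo[5.3.0]decane-4,6-diol | O[C@H]2C[C@@]3(C)O[C@H]3C[C@@]3(C)CC[C@@](O)(C(C)C)[C@H]23 | intermediate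
20 | 3,4-dimethoxybenzoic acid | COc1ccc(C(=O)O)cc1OC | starting material
21 | CNP0251065.1 | COc1ccc(C(=O)O[C@H]2C[C@@]3(C)O[C@H]3C[C@@]3(C)CC[C@@](O)(C(C)C)[C@H]23)cc1OC | target

**Step count and least certain steps**

Total: 16 steps. Longest linear sequence: 16 steps (1 to 21); 10 and 20 are bought and enter at steps 8 and 16.

Step 8 (key step). Most likely failures: the oxidative opening or the alkyne insertion stalls because the vinyl-bearing carbon is fully substituted and the alkyne is internal and silylated, or the alkyne is consumed by oligomerisation, or regiocontrol in the insertion is lost.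
Fallback: the same C5–C10 bond is opened stepwise and ring B is closed by metathesis. It sets out from 5. (H2C=CH)2CuLi opens the doubly activated cyclopropane at the methylene by homoconjugate addition to give methyl (2R)-2-methyl-5-oxo-2-(prop-2-en-1-yl)cyclopentane-1-carboxylate F1. Ketalisation as in step 4, followed by NaOMe equilibration to place the ester trans to the allyl group, gives methyl (6R,7R)-7-methyl-7-(prop-2-en-1-yl)-1,4-dioxaspiro[4.4]nonane-6-carboxylate F2. Aminolysis with N,O-dimethylhydroxylamine hydrochloride and iPrMgCl gives the corresponding N-methoxy-N-methylamide F3. H2C=C(CH3)CH2MgCl converts it into the 2-methylallyl ketone F4. Ring-closing metathesis with the second-generation Grubbs catalyst forms the C8=C9 alkene of (1R,5S)-4,4-ethylenedioxy-1,8-dimethylbicyclo[5.3.0]dec-8-en-6-one F5. NaBH4 reduction then returns to the route at 14.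

Step 9. Most likely failures: poor facial selectivity in the protonation at C5 (the methylene C10 also leans out of the enolate plane on the α face), giving cis-fused material that would then misdirect step 12; or migration of the C8=C9 alkene into conjugation during the short life of ketone 12.
Fallback: the isopropyl group is added while C5 is still trigonal and C5 is settled afterwards by equilibration. It sets out from 11. Aqueous TFA removes both silyl groups and the ketal to give (1R)-1,8-dimethylbicyclo[5.3.0]dec-8-ene-4,6-dione F6. O-silylation (TBSOTf, Et3N) should give mainly the enol ether with the double bond exocyclic to the five-membered ring, (1R)-6-(tert-butyldimethylsilyloxy)-1,8-dimethylbicyclo[5.3.0]deca-5,8-dien-4-one F7. iPrMgCl/CeCl3 adds to the C4 carbonyl from the face opposite the angular methyl group to give the tertiary carbinol (1R,4R)-6-(tert-butyldimethylsilyloxy)-1,8-dimethyl-4-(propan-2-yl)bicyclo[5.3.0]deca-5,8-dien-4-ol F8. TBAF/AcOH then gives 17, in which brief DBU treatment should favour the trans-fused epimer because it keeps the isopropyl group trans to C6. The route is rejoined at 17.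

Step 12. Most likely failures: enolisation or β-hydride reduction by the branched reagent instead of addition, retro-aldol of the β-alkoxide, or loss of facial selectivity through chelation of the C6 alkoxide.
Fallback: a less hindered sp2 nucleophile without β-hydrogens is used and then saturated. It sets out from 15. Isopropenylmagnesium bromide/CeCl3 gives (1R,4S,5S,6R)-1,8-dimethyl-4-(prop-1-en-2-yl)bicyclo[5.3.0]dec-8-ene-4,6-diol F9, which has the same spatial arrangement at C4 as 16. Hydrogenation with RhCl(PPh3)3 reduces the 1,1-disubstituted alkene and spares the trisubstituted ring alkene, returning to the route at 16.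

Step 15. Most likely failures: transannular opening of the new epoxide by the C4 hydroxyl under the Lewis-acidic catalyst, or weak direction by a homoallylic hydroxyl leading to a mixture of faces.
Fallback: reagent control replaces substrate direction. It sets out from 18. Steglich esterification with 20 gives (1R,4R,5S,6S)-4-hydroxy-1,8-dimethyl-4-(propan-2-yl)bicyclo[5.3.0]dec-8-en-6-yl 3,4-dimethoxybenzoate F10. Shi epoxidation (fructose-derived ketone of the enantiomer that attacks the α face, KHSO5, K2CO3 buffer, 0 °C) of the trisubstituted alkene, whose β face is also shielded by the angular methyl group, gives 21 directly.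

Step 3. Most likely failure: insufficient enantioselectivity with a small methyl ester on the diazo carbon.
Fallback: enantiomeric enrichment by crystallisation. It sets out from 7 of low enantiomeric purity. The salt with 1-phenylethylamine (the enantiomer that gives the less soluble salt of the wanted acid), 1-phenylethylammonium (1R,5R)-5-methylspiro[bicyclo[3.1.0]hexane-2,2'-[1,3]dioxolane]-1-carboxylate F11, is recrystallised and acidified to return 7.

**Further compounds**

F1 | step 8 | methyl (2R)-2-methyl-5-oxo-2-(prop-2-en-1-yl)cyclopentane-1-carboxylate | C=CC[C@@]1(C)CCC(=O)C1C(=O)OC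
F2 | step 8 | methyl (6R,7R)-7-methyl-7-(prop-2-en-1-yl)-1,4-dioxaspiro[4.4]nonane-6-carboxylate | C=CC[C@@]1(C)CCC2(OCCO2)[C@@H]1C(=O)OC
F3 | step 8 | (6R,7R)-N-methoxy-N,7-dimethyl-7-(prop-2-en-1-yl)-1,4-dioxaspiro[4.4]nonane-6-carboxamide | C=CC[C@@]1(C)CCC2(OCCO2)[C@@H]1C(=O)N(C)OC
F4 | step 8 | 3-methyl-1-[(6S,7R)-7-methyl-7-(prop-2-en-1-yl)-1,4-dioxaspiro[4.4]nonan-6-yl]but-3-en-1-one | C=CC[C@@]1(C)CCC2(OCCO2)[C@@H]1C(=O)CC(C)=C
F5 | step 8 | (1R,5S)-4,4-ethylenedioxy-1,8-dimethylbicyclo[5.3.0]dec-8-en-6-one | O=C2CC(C)=CC[C@@]3(C)CCC4(OCCO4)[C@H]23
F6 | step 9 | (1R)-1,8-dimethylbicyclo[5.3.0]dec-8-ene-4,6-dione | O=C2CC(C)=CC[C@@]3(C)CCC(=O)C23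
F7 | step 9 | (1R)-6-(tert-butyldimethylsilyloxy)-1,8-dimethylbicyclo[5.3.0]deca-5,8-dien-4-one | CC(C)(C)[Si](C)(C)OC1=C2C(=O)CC[C@]2(C)CC=C(C)C1
F8 | step 9 | (1R,4R)-6-(tert-butyldimethylsilyloxy)-1,8-dimethyl-4-(propan-2-yl)bicyclo[5.3.0]deca-5,8-dien-4-ol | CC(C)(C)[Si](C)(C)OC1=C2[C@](O)(C(C)C)CC[C@]2(C)CC=C(C)C1
F9 | step 12 | (1R,4S,5S,6R)-1,8-dimethyl-4-(prop-1-en-2-yl)bicyclo[5.3.0]dec-8-ene-4,6-diol | O[C@@H]2CC(C)=CC[C@@]3(C)CC[C@@](O)(C(C)=C)[C@H]23
F10 | step 15 | (1R,4R,5S,6S)-4-hydroxy-1,8-dimethyl-4-(propan-2-yl)bicyclo[5.3.0]dec-8-en-6-yl 3,4-dimethoxybenzoate | COc1ccc(C(=O)O[C@H]2CC(C)=CC[C@@]3(C)CC[C@@](O)(C(C)C)[C@H]23)cc1OC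
F11 | step 3 | 1-phenylethylammonium (1R,5R)-5-methylspiro[bicyclo[3.1.0]hexane-2,2'-[1,3]dioxolane]-1-carboxylate (one amine enantiomer, drawn without its configuration) | CC([NH3+])c1ccccc1.[O-]C(=O)[C@]12C[C@@]1(C)CCC23OCCO3
A1 | alternative 1 | (5R)-2-diazo-5-(2-methoxy-4-methylphenyl)-6-methyl-5-(triethylsilyloxy)heptan-3-one | CC(=[N+]=[N-])C(=O)C[C@@](O[Si](CC)(CC)CC)(C(C)C)c1ccc(C)cc1OC
A2 | alternative 1 | (1R,4R)-6-methoxy-1,8-dimethyl-4-(propan-2-yl)-4-(triethylsilyloxy)bicyclo[5.3.0]deca-5,7,9-trien-2-one (daucane numbering) | COC1=C2[C@](O[Si](CC)(CC)CC)(C(C)C)CC(=O)[C@]2(C)C=CC(C)=C1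
A3 | alternative 2 | methyl 2-diazo-3-methylbut-3-enoate | COC(=O)C(=[N+]=[N-])C(C)=C
A4 | alternative 2 | 3-methylfuran | Cc1ccoc1
A5 | alternative 2 | methyl 3,6-dimethyl-8-oxabicyclo[3.2.1]octa-2,6-diene-2-carboxylate | COC(=O)C1=C(C)C[C@@H]2O[C@H]1C=C2C
A6 | alternative 3 | (6S)-3,6-dimethyl-6-(4-methyl-3-oxopentyl)cyclohept-2-en-1-one | O=C1C=C(C)CC[C@@](C)(CCC(=O)C(C)C)C1
A7 | alternative 3 | (1S,4R,5R)-4-hydroxy-1,8-dimethyl-4-(propan-2-yl)bicyclo[5.3.0]dec-7-en-6-one (daucane numbering) | O=C1C=C(C)CC[C@@]2(C)CC[C@@](O)(C(C)C)[C@H]12
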